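G, the product, is wanted at its top, and the readings below do not show that top directly.

| flask | J | remark | time |
|---|---|---|---|
| gamma | 20 mM | run made earlier |  |
| zeta | 29 mM | run made earlier |  |
| flask | 39 mM |  | 8.0 d |

| run | time / d | G / % |
|---|---|---|
| gamma | 0.104 | 52.2 |
| gamma | 0.417 | 44.1 |
| gamma | 2.08 | 10.0 |
| gamma | 10.0 | 6.9 |
| zeta | 0.104 | 52.2 |
| zeta | 0.417 | 44.3 |
| zeta | 2.08 | 9.3 |
| zeta | 10.0 | 5.5 |

(scatter of a reading: 0.5 percentage points)

* time, not beyond 8.0 d, at which the flask holds most G
* the amount of G, in percent of the J charged, at that time



*Does the charge change the early shares?* Not visibly: the first two readings of gamma and zeta agree within the scatter. So I treat the early curve as first order and reckon from zeta, the run nearest this flask in charge.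

*How fast is G lost?* I take the last reading, 5.5%, as a floor. Above it, the share falls between the middle readings at 1.40 d⁻¹; this is the loss clock, counted in turnovers.

*But isn't G already falling at the first reading?* That is the weak spot. The loss line, run back from the second reading, has a starting height of 69.5% above the floor. At 0.104 d it stands 13 percentage points above the reading, which is more than the scatter. So I read G as still being made then, and that shortfall gives a making clock of 15.8 d⁻¹.

*Where, then, is the top?* It lies where making and loss balance: at the logarithm of the ratio of the clocks divided by their difference, 0.168 d, my crossing time. By then making has counted 2.65 turnovers and loss 0.235, and I expect G at 55.6%.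

The forecast gave 0.08 d (0.02 d to 0.2 d) and 54% (52% to 62%), noting that “no run samples the rise”, so its time stands earlier than my crossing time.

The flask holds most G, 56.4%, at 0.176 d.

    J ⇌ G (K = 12.0, k = 0.440 h⁻¹)
    G ⇌ D (K = 14.0, k = 0.0720 h⁻¹)
    J ⇌ Z (K = 3.10, k = 0.0870 h⁻¹)
    2 J → Q (k = 0.440 L mol⁻¹ h⁻¹)

Against that time stands the crossing time of 0.168 d, and a flask charged with half the J peaks at 0.177 d. In this flask, J goes into G with a half-life of 0.066 d, shorter than the 0.40 d of G into D, each counted by its forward rate alone. At 0.176 d this flask holds 56.4% G beside 12.7% D, and at 8.00 d it holds 6.41% G beside 87.6% D.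

The readings were generated by integration from invented constants; noise was put on by code.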